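**Retrosynthetic overview** (chroman numbering: O1, C2, C3, C4, C4a, C5–C8, C8a)

1. Target 15 is a (4R)-chroman-4-ol with OH at C5 and C7, methyl at C6 and a 3-phenylpropanoyl group at C8. The two phenols are unmasked last (SEM ethers, fluoride), and the C8–acyl bond is cut to an aryllithium at C8 (the only ring C–H, between O1 and O7) plus Weinreb amide 12.
2. The strategy rests on the dihydropyran ring: C4 is a secondary benzylic carbinol bonded to arene carbon C4a and tied back through C3 and C2 (CMe2) to the aryl ether oxygen O1. Cutting C4–C4a gives a 3-aryloxy-3-methylbutanal with bromine on the future C4a (9); a nickel-catalysed asymmetric aryl–aldehyde reductive coupling closes the ring and sets C4 in one step.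
3. Aldehyde 9 comes from terminal alkyne 7 (hydroboration–oxidation), the bromine from bromination of 6 at one of two equivalent positions, and ether 6 from phenol 4 and 3-chloro-3-methylbut-1-yne 5.
4. Phenol 4 comes from 2-methylresorcinol 1 by SEM protection, iridium-catalysed C–H borylation at the only unhindered C–H (para to the methyl) and oxidation. The mirror symmetry of 2, 4 and 6 removes every regiochemical question.
5. Ring order: the arene is bought and the phenyl ring arrives with 11; the pyran ring is the only ring formed (step 6).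

Key step: step 6

Assumption: the aldehyde face favoured by a given enantiomer of the bis(oxazoline) ligand cannot be predicted with confidence. The enantiomer that furnishes the 4R alcohol is the one used, and the configuration of 10 is to be checked (Mosher esters).

**Route**

Step 1
Reactants: 1 2-methylresorcinol
Product: 2 2-methyl-1,3-bis{[2-(trimethylsilyl)ethoxy]methoxy}benzene
Conditions: NaH (2.4 equiv), DMF, 0 °C; SEMCl (2.3 equiv), 0 °C → rt
Reagents that add atoms: 2-(trimethylsilyl)ethoxymethyl chloride (SEMCl), C[Si](C)(C)CCOCCl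
Why: Williamson-type O-alkylation of the bis-phenoxide by the reactive chloromethyl ether protects both equivalent phenols as SEM acetals, which later direct metalation and come off with fluoride.

Step 2
Reactants: 2 2-methyl-1,3-bis{[2-(trimethylsilyl)ethoxy]methoxy}benzene
Product: 4 4-methyl-3,5-bis{[2-(trimethylsilyl)ethoxy]methoxy}phenol, via aryl pinacol boronate 3 (not isolated)
Conditions: [Ir(OMe)(cod)]2 (1.5 mol%), 4,4'-di-tert-butyl-2,2'-bipyridine (3 mol%), B2pin2 (1.0 equiv), THF, 80 °C; then aq. NaOH, 30% H2O2, 0 °C → rt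
Reagents that add atoms: bis(pinacolato)diboron, CC1(C)OB(OC1(C)C)B1OC(C)(C)C(C)(C)O1 (boryl group of 3 only); hydrogen peroxide, OO (phenol oxygen of 4)
Why: Iridium-catalysed C–H borylation is governed by sterics and should take the one C–H without an ortho substituent (meta to both acetal oxygens, para to the methyl), and basic peroxide then turns the C–B bond into C–O by a 1,2-aryl shift in the same flask.

Step 3
Reactants: 4 4-methyl-3,5-bis{[2-(trimethylsilyl)ethoxy]methoxy}phenol; 5 3-chloro-3-methylbut-1-yne
Product: 6 2-methyl-5-[(2-methylbut-3-yn-2-yl)oxy]-1,3-bis{[2-(trimethylsilyl)ethoxy]methoxy}benzene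
Conditions: K2CO3 (2 equiv), KI (0.1 equiv), CuI (5 mol%), acetone, 50 °C
Reagents that add atoms: none
Why: Copper-assisted propargylic substitution (through the copper acetylide and its zwitterionic allenylidene form) lets the phenoxide attack the tertiary carbon, a standard entry to aryl 1,1-dimethylpropargyl ethers, and 50 °C lies far below the onset of the propargyl Claisen rearrangement.

Step 4
Reactants: 6 2-methyl-5-[(2-methylbut-3-yn-2-yl)oxy]-1,3-bis{[2-(trimethylsilyl)ethoxy]methoxy}benzene
Product: 7 2-bromo-4-methyl-1-[(2-methylbut-3-yn-2-yl)oxy]-3,5-bis{[2-(trimethylsilyl)ethoxy]methoxy}benzene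
Conditions: NBS (1.0 equiv), MeCN, −20 → 0 °C, dark
Reagents that add atoms: N-bromosuccinimide, O=C1CCC(=O)N1Br
Why: Electrophilic aromatic bromination of a phloroglucinol-type triether is fast, the two open ring positions are equivalent by symmetry and each lies ortho to the propargyl ether oxygen, and one equivalent of NBS at low temperature should stop at the monobromide.

Step 5
Reactants: 7 2-bromo-4-methyl-1-[(2-methylbut-3-yn-2-yl)oxy]-3,5-bis{[2-(trimethylsilyl)ethoxy]methoxy}benzene
Product: 9 3-(2-bromo-4-methyl-3,5-bis{[2-(trimethylsilyl)ethoxy]methoxy}phenoxy)-3-methylbutanal, via alkenyl dicyclohexylborane 8 (not isolated)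
Conditions: Cy2BH (1.3 equiv, from BH3·SMe2 + cyclohexene, THF, 0 °C), THF, 0 °C → rt; then pH 7 phosphate buffer, 30% H2O2, 0 °C
Reagents that add atoms: dicyclohexylborane, C1CCC(CC1)BC1CCCCC1 (made in the flask from borane–dimethyl sulfide, B.CSC, and cyclohexene, C1CCC=CC1; boryl group of 8 only); hydrogen peroxide, OO (aldehyde oxygen of 9)
Why: The bulky dialkylborane adds once, syn and anti-Markovnikov, to the terminal alkyne (hydroboration), and oxidation of the alkenyl C–B bond gives the enol and hence the aldehyde, with the pH 7 buffer keeping the β-aryloxy aldehyde from E1cB loss of the aryloxide while the aryl bromide and the acetals stay inert.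

Step 6
Reactants: 9 3-(2-bromo-4-methyl-3,5-bis{[2-(trimethylsilyl)ethoxy]methoxy}phenoxy)-3-methylbutanal
Product: 10 (4R)-2,2,6-trimethyl-5,7-bis{[2-(trimethylsilyl)ethoxy]methoxy}-3,4-dihydro-2H-chromen-4-ol
Conditions: NiBr2(dme) (10 mol%), Ph-BOX [2,2'-(propane-2,2-diyl)bis(4-phenyl-4,5-dihydro-1,3-oxazole)] (12 mol%, enantiomer selected for the 4R alcohol), Mn powder (3 equiv), degassed DMA, 25–40 °C; then aq. NH4Cl
Reagents that add atoms: none
Why: Proposed new method: zerovalent nickel carrying the bis(oxazoline) should insert into the C–Br bond of 9, the tethered aldehyde then binds and inserts into the aryl–nickel bond, and the nickel alkoxide is passed on to manganese while the metal powder returns nickel to its low-valent state; the closest known reaction types are the nickel-catalysed enantioselective intramolecular reductive addition of aryl halides to tethered ketones (benzo-fused tertiary carbinols) and the catalytic asymmetric Nozaki–Hiyama–Kishi arylation of aldehydes, neither shown for an aldehyde acceptor with a bromide flanked by two oxygen substituents. The pyran ring closes by 6-exo-trig attack of arene carbon C4a on the aldehyde carbon C4, helped by the gem-dimethyl group at C2 (Thorpe–Ingold effect). C4 is the only stereocentre and the substrate is achiral, so its configuration is controlled by the chiral ligand on nickel, which differentiates the two faces of the nickel-bound aldehyde in the insertion. The site of ring closure needs no control because only the brominated carbon can bond and the tether reaches only the aldehyde. The step needs chemoselectivity for 1,2-addition over β-elimination of the aryloxide and over biaryl formation; the neutral, base-free reductant should secure the first, and the two ortho substituents together with the intramolecular acceptor the second.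

Step 7
Reactants: 11 3-phenylpropanoyl chloride
Product: 12 N-methoxy-N-methyl-3-phenylpropanamide
Conditions: MeNH(OMe)·HCl (1.1 equiv), K2CO3 (2.5 equiv), EtOAc/H2O, 0 °C → rt
Reagents that add atoms: N,O-dimethylhydroxylamine hydrochloride, CNOC.Cl
Why: Schotten–Baumann acylation of N,O-dimethylhydroxylamine by the acid chloride gives the Weinreb amide.

Step 8
Reactants: 10 (4R)-2,2,6-trimethyl-5,7-bis{[2-(trimethylsilyl)ethoxy]methoxy}-3,4-dihydro-2H-chromen-4-ol; 12 N-methoxy-N-methyl-3-phenylpropanamide
Product: 14 1-[(4R)-4-hydroxy-2,2,6-trimethyl-5,7-bis{[2-(trimethylsilyl)ethoxy]methoxy}-3,4-dihydro-2H-chromen-8-yl]-3-phenylpropan-1-one, via dilithio chromanolate 13 (not isolated)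
Conditions: n-BuLi (2.3 equiv), TMEDA (2.3 equiv), THF, 0 °C, 1 h; then 12 (1.5 equiv), −78 → 0 °C; aq. NH4Cl
Reagents that add atoms: n-butyllithium, [Li]CCCC (lithium of 13 only)
Why: The first equivalent of n-BuLi makes the C4 lithium alkoxide and the second removes the only ring hydrogen, at C8 between O1 and the C7 acetal oxygen (directed ortho-metalation by two cooperating oxygen groups), and the aryllithium adds to 12 to give a chelated tetrahedral adduct that releases the ketone only on work-up (Weinreb ketone synthesis), so over-addition is excluded and C4 is not touched.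

Step 9
Reactants: 14 1-[(4R)-4-hydroxy-2,2,6-trimethyl-5,7-bis{[2-(trimethylsilyl)ethoxy]methoxy}-3,4-dihydro-2H-chromen-8-yl]-3-phenylpropan-1-one
Product: 15 1-[(4R)-4,5,7-trihydroxy-2,2,6-trimethyl-3,4-dihydro-2H-chromen-8-yl]-3-phenylpropan-1-one (the target)
Conditions: TBAF (8 equiv), THF/DMPU, 4 Å MS, 50 °C; aq. NH4Cl
Reagents that add atoms: none
Why: Fluoride attacks silicon in each SEM group and the acetal fragments to fluorotrimethylsilane, ethylene, formaldehyde and the phenoxide, a cleavage eased by the acyl group ortho to O7 and para to O5, while the non-acidic medium should spare the readily ionised C4 benzylic carbinol and its configuration.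

**Compound list**

1 | 2-methylresorcinol | Cc1c(O)cccc1O | starting material
2 | 2-methyl-1,3-bis{[2-(trimethylsilyl)ethoxy]methoxy}benzene | Cc1c(OCOCC[Si](C)(C)C)cccc1OCOCC[Si](C)(C)C | intermediate
3 | 2-(4-methyl-3,5-bis{[2-(trimethylsilyl)ethoxy]methoxy}phenyl)-4,4,5,5-tetramethyl-1,3,2-dioxaborolane (not isolated) | Cc1c(OCOCC[Si](C)(C)C)cc(B2OC(C)(C)C(C)(C)O2)cc1OCOCC[Si](C)(C)C | intermediate
4 | 4-methyl-3,5-bis{[2-(trimethylsilyl)ethoxy]methoxy}phenol | Cc1c(OCOCC[Si](C)(C)C)cc(O)cc1OCOCC[Si](C)(C)C | intermediate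
5 | 3-chloro-3-methylbut-1-yne | CC(C)(Cl)C#C | starting material
6 | 2-methyl-5-[(2-methylbut-3-yn-2-yl)oxy]-1,3-bis{[2-(trimethylsilyl)ethoxy]methoxy}benzene | Cc1c(OCOCC[Si](C)(C)C)cc(OC(C)(C)C#C)cc1OCOCC[Si](C)(C)C | intermediate
7 | 2-bromo-4-methyl-1-[(2-methylbut-3-yn-2-yl)oxy]-3,5-bis{[2-(trimethylsilyl)ethoxy]methoxy}benzene | Cc1c(OCOCC[Si](C)(C)C)cc(OC(C)(C)C#C)c(Br)c1OCOCC[Si](C)(C)C | intermediate
8 | [(E)-3-(2-bromo-4-methyl-3,5-bis{[2-(trimethylsilyl)ethoxy]methoxy}phenoxy)-3-methylbut-1-en-1-yl]dicyclohexylborane (not isolated) | Cc1c(OCOCC[Si](C)(C)C)cc(OC(C)(C)/C=C/B(C2CCCCC2)C2CCCCC2)c(Br)c1OCOCC[Si](C)(C)C | intermediate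
9 | 3-(2-bromo-4-methyl-3,5-bis{[2-(trimethylsilyl)ethoxy]methoxy}phenoxy)-3-methylbutanal | Cc1c(OCOCC[Si](C)(C)C)cc(OC(C)(C)CC=O)c(Br)c1OCOCC[Si](C)(C)C | intermediate
10 | (4R)-2,2,6-trimethyl-5,7-bis{[2-(trimethylsilyl)ethoxy]methoxy}-3,4-dihydro-2H-chromen-4-ol | Cc1c(OCOCC[Si](C)(C)C)cc2c(c1OCOCC[Si](C)(C)C)[C@H](O)CC(C)(C)O2 | intermediate
11 | 3-phenylpropanoyl chloride | O=C(Cl)CCc1ccccc1 | starting material
12 | N-methoxy-N-methyl-3-phenylpropanamide | CON(C)C(=O)CCc1ccccc1 | intermediate
13 | lithium (4R)-8-lithio-2,2,6-trimethyl-5,7-bis{[2-(trimethylsilyl)ethoxy]methoxy}-3,4-dihydro-2H-chromen-4-olate (not isolated) | Cc1c(OCOCC[Si](C)(C)C)c([Li])c2c(c1OCOCC[Si](C)(C)C)[C@H](O[Li])CC(C)(C)O2 | intermediate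
14 | 1-[(4R)-4-hydroxy-2,2,6-trimethyl-5,7-bis{[2-(trimethylsilyl)ethoxy]methoxy}-3,4-dihydro-2H-chromen-8-yl]-3-phenylpropan-1-one | Cc1c(OCOCC[Si](C)(C)C)c(C(=O)CCc3ccccc3)c2c(c1OCOCC[Si](C)(C)C)[C@H](O)CC(C)(C)O2 | intermediate
15 | 1-[(4R)-4,5,7-trihydroxy-2,2,6-trimethyl-3,4-dihydro-2H-chromen-8-yl]-3-phenylpropan-1-one | Cc1c(O)c(C(=O)CCc2ccccc2)c2c(c1O)[C@H](O)CC(C)(C)O2 | target

**Step count**

Total: 9 steps. Longest linear sequence: 8 steps (steps 1–6, 8 and 9); step 7 is a one-step branch.

**Steps most likely to fail**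

Step 6 (the proposed new method). Oxidative addition into the electron-rich C–Br bond flanked by two ortho oxygens may be slow, and the aldehyde could meanwhile be lost by β-elimination of the aryloxide or by reduction. Facial selectivity at the aldehyde may be poor, and the nickel alkoxide may lose a β-hydride to give the ketone oxidation level. The fallback separates ring closure from stereocontrol and uses known reactions only. It sets out from 9 and returns at 10.
- Pinnick oxidation (NaClO2, NaH2PO4, 2-methylbut-2-ene, t-BuOH/H2O) should give 3-(2-bromo-4-methyl-3,5-bis{[2-(trimethylsilyl)ethoxy]methoxy}phenoxy)-3-methylbutanoic acid F1.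
- Parham cyclisation (n-BuLi, 2.2 equiv, THF, −100 °C) forms the carboxylate, exchanges bromine for lithium and acylates the aryllithium on the lithium carboxylate, which should give 2,2,6-trimethyl-5,7-bis{[2-(trimethylsilyl)ethoxy]methoxy}-2,3-dihydro-4H-chromen-4-one F2.
- Noyori asymmetric transfer hydrogenation (RuCl[(R,R)-TsDPEN](p-cymene), HCO2H/Et3N) of this aryl alkyl ketone should deliver the (4R)-alcohol 10, the arene acting as the large group as in the reduction of simple chroman-4-ones.

Step 8. Metalation of the alkoxide-bearing arene may be incomplete, or the hindered aryllithium may take a proton from the enolisable amide instead of adding, returning 10. The fallback sets out from 10 and returns at 15.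
- TBSCl and imidazole in DMF should give tert-butyl(dimethyl){[(4R)-2,2,6-trimethyl-5,7-bis{[2-(trimethylsilyl)ethoxy]methoxy}-3,4-dihydro-2H-chromen-4-yl]oxy}silane F3.
- Lithiation at C8 (n-BuLi/TMEDA, THF, 0 °C) and addition to the more electrophilic 3-phenylpropanal at −78 °C should give 1-[(4R)-4-[(tert-butyldimethylsilyl)oxy]-2,2,6-trimethyl-5,7-bis{[2-(trimethylsilyl)ethoxy]methoxy}-3,4-dihydro-2H-chromen-8-yl]-3-phenylpropan-1-ol F4, as a mixture of epimers at the new carbinol carbon, which is of no consequence.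
- Dess–Martin periodinane with NaHCO3 in CH2Cl2 should give the ketone 1-[(4R)-4-[(tert-butyldimethylsilyl)oxy]-2,2,6-trimethyl-5,7-bis{[2-(trimethylsilyl)ethoxy]methoxy}-3,4-dihydro-2H-chromen-8-yl]-3-phenylpropan-1-one F5.
- The fluoride conditions of step 9 then remove the silyl ether and both SEM groups together to reach 15.

Step 5. The aryloxide may be lost by β-elimination (retro-oxa-Michael) during the aqueous oxidative work-up, or the alkenylborane may be oxidised incompletely at neutral pH. The fallback passes through the alcohol oxidation level, so the carbonyl group first appears under neutral, non-aqueous conditions. It sets out from 7 and returns at 9.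
- Semi-hydrogenation (H2, Pd/CaCO3 poisoned with Pb(OAc)2, quinoline, EtOAc, rt) should give 2-bromo-4-methyl-1-[(2-methylbut-3-en-2-yl)oxy]-3,5-bis{[2-(trimethylsilyl)ethoxy]methoxy}benzene F6.
- Hydroboration with 9-BBN (THF, rt) and NaOH/H2O2 oxidation should give the base-stable 3-(2-bromo-4-methyl-3,5-bis{[2-(trimethylsilyl)ethoxy]methoxy}phenoxy)-3-methylbutan-1-ol F7.
- Dess–Martin periodinane with NaHCO3 (CH2Cl2, 0 °C) should give 9.

**Further compounds**

F1 | step 6 | 3-(2-bromo-4-methyl-3,5-bis{[2-(trimethylsilyl)ethoxy]methoxy}phenoxy)-3-methylbutanoic acid | Cc1c(OCOCC[Si](C)(C)C)cc(OC(C)(C)CC(=O)O)c(Br)c1OCOCC[Si](C)(C)C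
F2 | step 6 | 2,2,6-trimethyl-5,7-bis{[2-(trimethylsilyl)ethoxy]methoxy}-2,3-dihydro-4H-chromen-4-one | Cc1c(OCOCC[Si](C)(C)C)cc2c(c1OCOCC[Si](C)(C)C)C(=O)CC(C)(C)O2
F3 | step 8 | tert-butyl(dimethyl){[(4R)-2,2,6-trimethyl-5,7-bis{[2-(trimethylsilyl)ethoxy]methoxy}-3,4-dihydro-2H-chromen-4-yl]oxy}silane | Cc1c(OCOCC[Si](C)(C)C)cc2c(c1OCOCC[Si](C)(C)C)[C@H](O[Si](C)(C)C(C)(C)C)CC(C)(C)O2
F4 | step 8 | 1-[(4R)-4-[(tert-butyldimethylsilyl)oxy]-2,2,6-trimethyl-5,7-bis{[2-(trimethylsilyl)ethoxy]methoxy}-3,4-dihydro-2H-chromen-8-yl]-3-phenylpropan-1-ol (both epimers at the new carbinol carbon) | Cc1c(OCOCC[Si](C)(C)C)c(C(O)CCc3ccccc3)c2c(c1OCOCC[Si](C)(C)C)[C@H](O[Si](C)(C)C(C)(C)C)CC(C)(C)O2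
F5 | step 8 | 1-[(4R)-4-[(tert-butyldimethylsilyl)oxy]-2,2,6-trimethyl-5,7-bis{[2-(trimethylsilyl)ethoxy]methoxy}-3,4-dihydro-2H-chromen-8-yl]-3-phenylpropan-1-one | Cc1c(OCOCC[Si](C)(C)C)c(C(=O)CCc3ccccc3)c2c(c1OCOCC[Si](C)(C)C)[C@H](O[Si](C)(C)C(C)(C)C)CC(C)(C)O2
F6 | step 5 | 2-bromo-4-methyl-1-[(2-methylbut-3-en-2-yl)oxy]-3,5-bis{[2-(trimethylsilyl)ethoxy]methoxy}benzene | Cc1c(OCOCC[Si](C)(C)C)cc(OC(C)(C)C=C)c(Br)c1OCOCC[Si](C)(C)C
F7 | step 5 | 3-(2-bromo-4-methyl-3,5-bis{[2-(trimethylsilyl)ethoxy]methoxy}phenoxy)-3-methylbutan-1-ol | Cc1c(OCOCC[Si](C)(C)C)cc(OC(C)(C)CCO)c(Br)c1OCOCC[Si](C)(C)C
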